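**Plan**

- Retrosynthesis (carotenoid numbering, primed locants for the half with the saturated ring): the C9'–C10' single bond is cut first, giving a C27 retro-polyenyl metal and a C13 dienyl iodide. In the C27 half, C10'=C11' goes back to a terminal alkyne, the whole retro shift goes back to a C12' ethynyl carbinol (C12'–OH and H-4 lost as water), and C11'–C12', C13'=C14' and C15=C15' lead back to retinal. In the C13 half, C9'–I, C7'–C8' and the ring bond C1'–C6' lead back to (S)-citronellal.
- Forward, C13 half: the saturated ring closes first by cation–olefin cyclisation, its exocyclic C6'=C7' bond is fixed as an enol triflate, propyne brings C8' and C9', and hydrozirconation–iodination gives the iodide.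
- Forward, C27 half: the trimethylcyclohexene ring comes ready-made in retinal; two Wittig steps and an ethynyl addition lengthen the chain, and one dehydration moves all nine C=C bonds into the retro positions (C4=C5 in the ring through C13'=C12'). The two halves are joined last.
- Enabling feature: C10'=C11' is the 1,2-disubstituted E terminus of the C27 polyene, and C9' is the methyl-bearing terminus of the diene C9'=C8'–C7'=C6' exocyclic to the saturated ring. C10' can therefore be carried as an alkyne CH, which also confines the C12' cation so that only H-4 of the cyclohexene ring can be lost, and is turned into the alkenyl metal by syn-hydrometalation in the coupling flask.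
- Stereochemistry: C5' (S) is C3 of (S)-citronellal and is never touched. The chain C=C bonds are E from stabilised ylides, thermodynamic dehydration, syn-hydrozirconation and coupling with retention; the two exocyclic bonds follow allylic strain (C8 syn to C1, C8' syn to C5').

Key step: step 10

Remark on the chemistry: (S)-citronellal of high enantiomeric purity and all-trans-retinal are taken as the commercial starting materials; all polyenes are handled under argon in dim light and, once the C9'=C8'–C7'=C6' diene exists, at or below room temperature.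

**Route**

Step 1
Reactants: 1 (S)-citronellal
Product: 2 (3S)-3,7-dimethylocta-1,6-dien-1-yl acetate (E/Z mixture at C1=C2)
Conditions: Ac2O, CH3CO2K, Et3N, 120 °C
Reagents that add atoms: acetic anhydride, CC(=O)OC(C)=O
Why: Enol acetylation of the aldehyde masks the carbonyl group as a nucleophilic enol ester for the cyclisation; the C3 stereocentre is not involved.

Step 2
Reactants: 2 (3S)-3,7-dimethylocta-1,6-dien-1-yl acetate
Product: 3 (6S)-2,2,6-trimethylcyclohexane-1-carbaldehyde (both C1 epimers)
Conditions: 85% H3PO4, toluene, 100 °C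
Reagents that add atoms: none
Why: Cation–olefin cyclisation in which protonation of the trisubstituted C6=C7 bond gives a tertiary cation that is captured by the enol acetate carbon C2 in a six-membered closure and the acetoxycarbenium ion is hydrolysed to the aldehyde; the methyl-bearing centre (C3 of 1, C6 of 3) is untouched and stays S, and the new C1 centre needs no control because it becomes sp2 in step 3.

Step 3
Reactants: 3 (6S)-2,2,6-trimethylcyclohexane-1-carbaldehyde
Product: 5 (E)-[(6S)-2,2,6-trimethylcyclohexylidene]methyl trifluoromethanesulfonate, via potassium enolate 4 (not isolated)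
Conditions: KN(SiMe3)2, THF, −78 °C; then PhNTf2, −78 °C to rt
Reagents that add atoms: N-phenylbis(trifluoromethanesulfonimide), O=S(=O)(N(c1ccccc1)S(=O)(=O)C(F)(F)F)C(F)(F)F
Why: Enol triflate formation by kinetic deprotonation at the only α-hydrogen and O-sulfonylation; 1,3-allylic strain should turn the enolate oxygen toward the C6 methine and away from the gem-dimethyl carbon, which gives the E isomer needed, and the C6 stereocentre is not acidic.

Step 4
Reactants: 5 (E)-[(6S)-2,2,6-trimethylcyclohexylidene]methyl trifluoromethanesulfonate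
Product: 6 (1E,6S)-1-(but-2-yn-1-ylidene)-2,2,6-trimethylcyclohexane
Conditions: propyne, PdCl2(PPh3)2 (cat.), CuI (cat.), i-Pr2NH, THF, 0 °C to rt
Reagents that add atoms: propyne, CC#C
Why: Sonogashira coupling of the alkenyl triflate proceeds with retention of the double-bond geometry and brings in C8', C9' and the C9' methyl group.

Step 5
Reactants: 6 (1E,6S)-1-(but-2-yn-1-ylidene)-2,2,6-trimethylcyclohexane
Product: 8 (1E,6S)-1-[(2E)-3-iodobut-2-en-1-ylidene]-2,2,6-trimethylcyclohexane, via alkenylzirconocene chloride 7 (not isolated)
Conditions: (C5H5)2Zr(H)Cl (excess), THF, 50 °C, dark; then I2, 0 °C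
Reagents that add atoms: iodine, [I][I]
Why: Syn-hydrozirconation of the internal alkyne, in which excess reagent and gentle warming let the regioisomeric alkenylzirconium species equilibrate to the one with zirconium on the less hindered, methyl-bearing carbon C9', followed by iodinolysis with retention to the (E)-2-iodoalkene.

Step 6
Reactants: 9 all-trans-retinal
Product: 10 β-apo-14'-carotenal, (2E,4E,6E,8E,10E)-5,9-dimethyl-11-(2,6,6-trimethylcyclohex-1-en-1-yl)undeca-2,4,6,8,10-pentaenal
Conditions: Ph3P=CHCHO (about one equivalent), toluene, 80 °C, dark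
Reagents that add atoms: (triphenylphosphoranylidene)acetaldehyde, O=CC=P(c1ccccc1)(c1ccccc1)c1ccccc1
Why: Wittig olefination with the stabilised formylmethylene ylide is E-selective and adds C15' and C14'; the ylide is kept near one equivalent to limit a second homologation.

Step 7
Reactants: 10 β-apo-14'-carotenal
Product: 11 β-apo-12'-carotenal, (2E,4E,6E,8E,10E,12E)-2,7,11-trimethyl-13-(2,6,6-trimethylcyclohex-1-en-1-yl)trideca-2,4,6,8,10,12-hexaenal
Conditions: Ph3P=C(CH3)CHO, toluene, 90 °C, dark
Reagents that add atoms: 2-(triphenylphosphoranylidene)propanal, CC(C=O)=P(c1ccccc1)(c1ccccc1)c1ccccc1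
Why: Wittig olefination with the stabilised α-methyl formyl ylide gives the (E)-2-methyl enal and installs C13', its methyl group and C12'.

Step 8
Reactants: 11 β-apo-12'-carotenal
Product: 13 C27 ethynyl carbinol (4E,6E,8E,10E,12E,14E)-4,9,13-trimethyl-15-(2,6,6-trimethylcyclohex-1-en-1-yl)pentadeca-4,6,8,10,12,14-hexaen-1-yn-3-ol (racemic at C3), via bromomagnesium alkoxide 12 (not isolated)
Conditions: HC≡CMgBr, THF, −20 to 0 °C; then pH 7 aqueous buffer
Reagents that add atoms: ethynylmagnesium bromide, C#C[Mg]Br
Why: 1,2-Addition of the alkynyl Grignard reagent to the polyenal gives the C12' carbinol; its new stereocentre is left racemic on purpose because it is destroyed in step 9.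

Step 9
Reactants: 13 C27 ethynyl carbinol
Product: 14 retro-C27 enyne (6E)-1,5,5-trimethyl-6-[(2E,4E,6E,8E,10E,12E)-3,7,12-trimethylpentadeca-2,4,6,8,10,12-hexaen-14-yn-1-ylidene]cyclohex-1-ene
Conditions: p-TsOH·H2O (cat.), 4 Å molecular sieves, toluene (dilute), 0 °C to rt, dark; then Et3N
Reagents that add atoms: none
Why: Acid-catalysed vinylogous E1 dehydration (the reaction type that turns retinol into anhydroretinol), in which ionisation at C12' gives a cation delocalised from C12' to C5, the alkyne blocks any proton loss on the C11' side, and loss of H-4 from the ring gives the fully conjugated retro-polyenyne as the thermodynamic all-E product with C8 syn to C1.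

Step 10
Reactants: 14 retro-C27 enyne; 8 (1E,6S)-1-[(2E)-3-iodobut-2-en-1-ylidene]-2,2,6-trimethylcyclohexane
Product: 17 (5'S)-4,5'-retro-β,β-carotene (all chain double bonds E), via alkenylzirconocene chloride 15 (not isolated), via alkenylzinc chloride 16 (not isolated)
Conditions: (C5H5)2Zr(H)Cl, THF, rt, dark; then ZnCl2, 8, Pd(PPh3)4 (cat.), THF, rt
Reagents that add atoms: none
Why: (C5H5)2Zr(H)Cl adds H–Zr syn across the terminal C10'≡C11' triple bond with zirconium on the terminal carbon C10', ZnCl2 transfers the alkenyl group to zinc, zerovalent palladium inserts into the C9'–I bond of 8, and transmetalation followed by reductive elimination forms the C9'–C10' bond with retention at both alkenyl carbons. The closest known reaction type is the hydrozirconation/Negishi alkenyl–alkenyl cross-coupling used to assemble conjugated polyenes, including couplings of α-substituted alkenyl iodides that need the zinc salt. No ring is closed and no stereocentre is created; the C5' centre, allylic to the new polyene, sees no acid, no base and no heat that could start a [1,5]-hydrogen shift from C5' to C9'. The step needs hydrometalation of one alkyne in the presence of nine C=C bonds and placement of the metal on C10'; both are secured because the alkyne is terminal while every C=C bond of 14 is conjugated and 1,2-di- or trisubstituted, and hence far slower toward the bulky zirconium hydride. The E geometry at C10'=C11' follows from the syn addition, and the E geometries at C9'=C8' and C7'=C6' are carried over from 8.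

**Compound list**

1 | (S)-citronellal, (3S)-3,7-dimethyloct-6-enal | O=CC[C@@H](C)CCC=C(C)C | starting material
2 | (3S)-3,7-dimethylocta-1,6-dien-1-yl acetate (E/Z mixture) | CC(=O)OC=C[C@@H](C)CCC=C(C)C | intermediate
3 | (6S)-2,2,6-trimethylcyclohexane-1-carbaldehyde (both C1 epimers) | O=CC1[C@@H](C)CCCC1(C)C | intermediate
4 | potassium enolate, potassium (E)-[(6S)-2,2,6-trimethylcyclohexylidene]methanolate | [K+].[O-]/C=C1\[C@@H](C)CCCC1(C)C | intermediate (not isolated)
5 | (E)-[(6S)-2,2,6-trimethylcyclohexylidene]methyl trifluoromethanesulfonate | O=S(=O)(O/C=C1\[C@@H](C)CCCC1(C)C)C(F)(F)F | intermediate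
6 | (1E,6S)-1-(but-2-yn-1-ylidene)-2,2,6-trimethylcyclohexane | CC#C/C=C1\[C@@H](C)CCCC1(C)C | intermediate
7 | alkenylzirconocene chloride, chlorobis(cyclopentadienyl){(2E)-4-[(1E,6S)-2,2,6-trimethylcyclohexylidene]but-2-en-2-yl}zirconium | Cl[Zr](C1C=CC=C1)(C1C=CC=C1)/C(C)=C/C=C1\[C@@H](C)CCCC1(C)C | intermediate (not isolated)
8 | (1E,6S)-1-[(2E)-3-iodobut-2-en-1-ylidene]-2,2,6-trimethylcyclohexane | I/C(C)=C/C=C1\[C@@H](C)CCCC1(C)C | intermediate
9 | all-trans-retinal | CC1=C(/C=C/C(C)=C/C=C/C(C)=C/C=O)C(C)(C)CCC1 | starting material
10 | β-apo-14'-carotenal (all-E C22 aldehyde) | CC1=C(/C=C/C(C)=C/C=C/C(C)=C/C=C/C=O)C(C)(C)CCC1 | intermediate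
11 | β-apo-12'-carotenal (all-E C25 aldehyde) | CC1=C(/C=C/C(C)=C/C=C/C(C)=C/C=C/C=C(C)/C=O)C(C)(C)CCC1 | intermediate
12 | bromomagnesium alkoxide of 13 | CC1=C(/C=C/C(C)=C/C=C/C(C)=C/C=C/C=C(C)/C(O[Mg]Br)C#C)C(C)(C)CCC1 | intermediate (not isolated)
13 | C27 ethynyl carbinol, (4E,6E,8E,10E,12E,14E)-4,9,13-trimethyl-15-(2,6,6-trimethylcyclohex-1-en-1-yl)pentadeca-4,6,8,10,12,14-hexaen-1-yn-3-ol (racemic) | CC1=C(/C=C/C(C)=C/C=C/C(C)=C/C=C/C=C(C)/C(O)C#C)C(C)(C)CCC1 | intermediate
14 | retro-C27 enyne, (6E)-1,5,5-trimethyl-6-[(2E,4E,6E,8E,10E,12E)-3,7,12-trimethylpentadeca-2,4,6,8,10,12-hexaen-14-yn-1-ylidene]cyclohex-1-ene | CC1=CCCC(C)(C)\C1=C/C=C(C)/C=C/C=C(C)/C=C/C=C/C(C)=C/C#C | intermediate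
15 | alkenylzirconocene chloride from 14 (zirconium on C10', 10'E) | CC1=CCCC(C)(C)\C1=C/C=C(C)/C=C/C=C(C)/C=C/C=C/C(C)=C/C=C/[Zr](Cl)(C1C=CC=C1)C1C=CC=C1 | intermediate (not isolated)
16 | alkenylzinc chloride from 15 (zinc on C10', 10'E) | CC1=CCCC(C)(C)\C1=C/C=C(C)/C=C/C=C(C)/C=C/C=C/C(C)=C/C=C/[Zn]Cl | intermediate (not isolated)
17 | (5'S)-4,5'-retro-β,β-carotene; all chain double bonds E, C8 syn to C1 at C6=C7, C8' syn to C5' at C6'=C7' | CC1=CCCC(C)(C)\C1=C/C=C(C)/C=C/C=C(C)/C=C/C=C/C(C)=C/C=C/C(C)=C/C=C1\[C@@H](C)CCCC1(C)C | target

**Count and risks**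

Total step count: 10. Longest linear sequence: 6 steps (steps 1, 2, 3, 4, 5 and 10); the retinal branch has 4 steps before the coupling.

Steps most likely to fail:

Step 9. As the conjugated cation grows, proton loss from the C9 and C13 methyl groups, capture by a nucleophile at another terminus and oligomerisation may compete with loss of H-4. The fallback moves the retro shift to a cation one vinylogue shorter and puts in C13' with its methyl group afterwards by carbometalation instead of carrying it through the ionisation. It sets out from 10. Addition of HC≡CMgBr should give the C24 ethynyl carbinol F1. The same acid-catalysed dehydration should give the retro-C24 enyne F2. Zirconium-catalysed syn-methylalumination of its terminal alkyne (AlMe3, (C5H5)2ZrCl2 cat.) should give the (E)-alkenyl(dimethyl)alane F3. This is coupled in the same flask with (bromoethynyl)triisopropylsilane (Pd(PPh3)4 cat., ZnCl2 cat.) to the silyl-protected enyne F4. Bu4NF removes the silyl group, and the sequence comes back to the route at 14.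

Step 10. Hydrozirconation may also attack the conjugated polyene, or the alkenylmetal may isomerise or homocouple before it is captured. The fallback keeps the alkyne through the coupling and makes the double bond afterwards. It sets out from 14 and 8. Sonogashira coupling (Pd(PPh3)4, CuI, i-Pr2NH, rt) should give the 10',11'-didehydro compound F5. Cis-selective semi-reduction of its triple bond with zinc dust activated by Cu(OAc)2 and AgNO3 in aqueous methanol should give the hindered (10'Z)-isomer F6. Iodine-catalysed Z-to-E isomerisation of this one hindered double bond at room temperature in diffuse light comes back to the route at 17.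

Step 3. Kinetic deprotonation may give poor control of the enolate geometry at the exocyclic double bond. The fallback puts the geometry under thermodynamic control in an isolable enol ester. It sets out from 3. Isopropenyl acetate with catalytic p-TsOH at reflux should give the equilibrated (E)-enol acetate F7, which can be freed from its Z isomer. MeLi (two equivalents, THF, 0 °C) cleaves it with retention of geometry to the lithium (E)-enolate F8, which is triflated with PhNTf2 and comes back to the route at 5.

Further compounds
F1 | step 9 | C24 ethynyl carbinol, (4E,6E,8E,10E,12E)-7,11-dimethyl-13-(2,6,6-trimethylcyclohex-1-en-1-yl)trideca-4,6,8,10,12-pentaen-1-yn-3-ol (racemic) | CC1=C(/C=C/C(C)=C/C=C/C(C)=C/C=C/C(O)C#C)C(C)(C)CCC1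
F2 | step 9 | retro-C24 enyne, (6E)-1,5,5-trimethyl-6-[(2E,4E,6E,8E,10E)-3,7-dimethyltrideca-2,4,6,8,10-pentaen-12-yn-1-ylidene]cyclohex-1-ene | CC1=CCCC(C)(C)\C1=C/C=C(C)/C=C/C=C(C)/C=C/C=C/C#C
F3 | step 9 | (E)-alkenyl(dimethyl)alane from F2 (methyl on C13', aluminium on C12') | CC1=CCCC(C)(C)\C1=C/C=C(C)/C=C/C=C(C)/C=C/C=C/C(C)=C/[Al](C)C
F4 | step 9 | C10'-triisopropylsilyl derivative of 14 | CC1=CCCC(C)(C)\C1=C/C=C(C)/C=C/C=C(C)/C=C/C=C/C(C)=C/C#C[Si](C(C)C)(C(C)C)C(C)C
F5 | step 10 | (5'S)-10',11'-didehydro-4,5'-retro-β,β-carotene | CC1=CCCC(C)(C)\C1=C/C=C(C)/C=C/C=C(C)/C=C/C=C/C(C)=C/C#C/C(C)=C/C=C1\[C@@H](C)CCCC1(C)C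
F6 | step 10 | (5'S,10'Z)-4,5'-retro-β,β-carotene | CC1=CCCC(C)(C)\C1=C/C=C(C)/C=C/C=C(C)/C=C/C=C/C(C)=C/C=C\C(C)=C\C=C1/[C@@H](C)CCCC1(C)C
F7 | step 3 | (E)-[(6S)-2,2,6-trimethylcyclohexylidene]methyl acetate | CC(=O)O/C=C1\[C@@H](C)CCCC1(C)C
F8 | step 3 | lithium (E)-[(6S)-2,2,6-trimethylcyclohexylidene]methanolate | [Li+].[O-]/C=C1\[C@@H](C)CCCC1(C)C
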